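**Retrosynthetic overview** (cembrane numbering: C1/C14 lactone fusion, C3/C4 oxirane, C7 carbinol, C8 exo-methylene carbon, C12 methyl, C13 acetate)
- The 14-membered carbocycle is closed last at C7–C8 by a Nozaki–Hiyama–Kishi reaction of a 2-bromoalkene with an aldehyde.
- The oxirane comes from Shi epoxidation of the (E)-C3=C4 alkene; the C13 acetate and the C7 aldehyde are adjusted late, without protecting groups.
- The cis-α-methylene-γ-butyrolactone (first ring) comes from a chelation-controlled indium Barbier union (C1–C14) of an eastern α-hydroxy aldehyde with a western (Z)-2-(bromomethyl)dienoate.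
- East: organocatalytic (Z)-crotylboration of 2,2-dimethoxyacetaldehyde sets C12/C13, then hydroboration and 2-bromoallylation. West: carboalumination/allylation of pent-4-yn-1-ol, then cross-metathesis.
- Ring order: lactone (step 5), oxirane (step 6), macrocycle (step 9).

Assumption: 2,2-dimethoxyacetaldehyde (compound 1, sold as a 60 % aqueous solution) is dried by extraction and distillation just before use.

Step 1
Reactants: 1 2,2-dimethoxyacetaldehyde; 2 (Z)-crotylboronic acid pinacol ester
Product: 3 (2R,3S)-1,1-dimethoxy-3-methylpent-4-en-2-ol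
Conditions: (R)-TRIP [(R)-3,3'-bis(2,4,6-triisopropylphenyl)-1,1'-binaphthyl-2,2'-diyl hydrogen phosphate] (5 mol %), 4 Å MS, toluene, −50 °C; aq. NaHCO3 work-up
Reagents that add atoms: none
Why: Proposed new method: chiral phosphoric acid-catalysed syn-selective (Z)-crotylboration of an α,α-dialkoxy aldehyde (a glyoxal mono-acetal), a substrate class on which this catalysis has not been demonstrated; the P–OH hydrogen-bonds the pseudo-axial boronate oxygen and P=O holds the formyl C–H, so the chair transition state with the acetal group equatorial exposes the aldehyde Re face (C13, R) and the Z geometry gives the syn methyl (C12, S), the closest known reaction type being phosphoric acid-catalysed allyl- and crotylboration of aryl, alkenyl and simple alkyl aldehydes with pinacol boronates.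

Step 2
Reactants: 3 (2R,3S)-1,1-dimethoxy-3-methylpent-4-en-2-ol; 4 2,3-dibromoprop-1-ene
Product: 6 (2R,3S)-7-bromo-1,1-dimethoxy-3-methyloct-7-en-2-ol, via alkylborane 5 (not isolated)
Conditions: 9-BBN (2.2 equiv), THF, 0 °C to rt; then KOtBu (3 equiv), CuOAc (10 mol %), 4 (2 equiv), THF, 0 °C to rt
Reagents that add atoms: none
Why: Anti-Markovnikov 9-BBN hydroboration of the terminal vinyl group followed by copper-catalysed alkylborane–allylic halide coupling, in which SN2 and SN2′ attack on 2,3-dibromopropene give the same 2-bromoalkene; no stereocenter is touched and the extra borane and base cover the free hydroxyl.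

Step 3
Reactants: 7 pent-4-yn-1-ol; 8 allyl bromide
Product: 10 (4E)-4-methylocta-4,7-dien-1-ol, via alkenylalane 9 (not isolated)
Conditions: AlMe3 (3 equiv), Cp2ZrCl2 (0.25 equiv), CH2Cl2, 0 °C to rt; then 8, Pd(PPh3)4 (3 mol %), THF, rt
Reagents that add atoms: trimethylaluminium, C[Al](C)C
Why: Negishi zirconium-catalysed carboalumination adds methyl and aluminium syn across the alkyne, and the zerovalent-palladium-catalysed coupling of the alkenylalane with allyl bromide proceeds with retention, fixing the (E)-trisubstituted alkene of the skipped diene.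

Step 4
Reactants: 10 (4E)-4-methylocta-4,7-dien-1-ol; 11 methyl 2-(bromomethyl)prop-2-enoate
Product: 12 methyl (2Z,5E)-2-(bromomethyl)-9-hydroxy-6-methylnona-2,5-dienoate
Conditions: second-generation Hoveyda–Grubbs catalyst [RuCl2(H2IMes)(=CH-C6H4-2-OiPr)] (5 mol %), 11 (3 equiv), 1,4-benzoquinone (10 mol %), CH2Cl2, 40 °C
Reagents that add atoms: none
Why: Olefin cross-metathesis of the terminal vinyl group (the trisubstituted alkene is inert) with the non-dimerising 1,1-disubstituted acrylate gives the more stable trisubstituted enoate with the chain trans to the ester and cis to CH2Br (2Z), as in methacrylate cross-metathesis, with benzoquinone suppressing isomerisation of the skipped diene.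

Step 5
Reactants: 6 (2R,3S)-7-bromo-1,1-dimethoxy-3-methyloct-7-en-2-ol; 12 methyl (2Z,5E)-2-(bromomethyl)-9-hydroxy-6-methylnona-2,5-dienoate
Product: 15 (4S,5R)-5-[(1R,2S)-6-bromo-1-hydroxy-2-methylhept-6-en-1-yl]-4-[(2E)-6-hydroxy-3-methylhex-2-en-1-yl]-3-methylideneoxolan-2-one, via hydroxy aldehyde 13 (not isolated), via hydroxy ester 14 (not isolated)
Conditions: 1 M aq. HCl, THF, 40 °C; then NaOAc (to pH 5), 12, indium powder (In), THF/H2O, rt; then TsOH·H2O (cat.), CH2Cl2, rt
Reagents that add atoms: water, O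
Why: Acetal hydrolysis frees the α-hydroxy aldehyde, whose hydroxyl and carbonyl chelate indium in the aqueous Barbier allylation so that the γ-carbon of the allyl unit adds anti to the C12 branch (Cram chelate, 13,14-syn) through a chair-like transition state giving the syn adduct known for (Z)-2-(bromomethyl)alk-2-enoates, and acid then closes the five-membered lactone on the C14 hydroxyl, setting C14 (R) and C1 (S) as the cis lactone.

Step 6
Reactants: 15 (4S,5R)-5-[(1R,2S)-6-bromo-1-hydroxy-2-methylhept-6-en-1-yl]-4-[(2E)-6-hydroxy-3-methylhex-2-en-1-yl]-3-methylideneoxolan-2-one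
Product: 16 (4S,5R)-5-[(1R,2S)-6-bromo-1-hydroxy-2-methylhept-6-en-1-yl]-4-{[(2R,3R)-3-(3-hydroxypropyl)-3-methyloxiran-2-yl]methyl}-3-methylideneoxolan-2-one
Conditions: Shi ketone (D-fructose-derived, 30 mol %), KHSO5 (as 2KHSO5·KHSO4·K2SO4), K2CO3, Bu4NHSO4, MeCN/CH2(OMe)2/aq. Na2B4O7 buffer (pH 10.5), 0 °C; Et3N-buffered silica
Reagents that add atoms: potassium peroxymonosulfate, [K+].[O-]S(=O)(=O)OO
Why: Shi asymmetric epoxidation, in which the chiral dioxirane delivers oxygen through a spiro transition state to the only electron-rich (E)-trisubstituted alkene and gives the (3R,4R)-oxirane under catalyst control, while the methylidene lactone and the bromoalkene are too electron-poor to react.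

Step 7
Reactants: 16 (4S,5R)-5-[(1R,2S)-6-bromo-1-hydroxy-2-methylhept-6-en-1-yl]-4-{[(2R,3R)-3-(3-hydroxypropyl)-3-methyloxiran-2-yl]methyl}-3-methylideneoxolan-2-one
Product: 17 (4S,5R)-5-[(1R,2S)-6-bromo-1-hydroxy-2-methylhept-6-en-1-yl]-4-{[(2R,3R)-3-methyl-3-(3-oxopropyl)oxiran-2-yl]methyl}-3-methylideneoxolan-2-one
Conditions: TEMPO (10 mol %), KBr (10 mol %), NaOCl (1.05 equiv), NaHCO3, CH2Cl2/H2O, 0 °C
Reagents that add atoms: none
Why: Anelli TEMPO oxidation, whose hindered oxoammonium oxidises the primary alcohol much faster than the flanked secondary C13 alcohol, and whose buffered basic medium spares the acid-sensitive epoxy alcohol; no stereocenter is affected.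

Step 8
Reactants: 17 (4S,5R)-5-[(1R,2S)-6-bromo-1-hydroxy-2-methylhept-6-en-1-yl]-4-{[(2R,3R)-3-methyl-3-(3-oxopropyl)oxiran-2-yl]methyl}-3-methylideneoxolan-2-one
Product: 18 (1R,2S)-6-bromo-2-methyl-1-[(2R,3S)-4-methylidene-3-{[(2R,3R)-3-methyl-3-(3-oxopropyl)oxiran-2-yl]methyl}-5-oxooxolan-2-yl]hept-6-en-1-yl acetate
Conditions: Ac2O, pyridine, DMAP (cat.), CH2Cl2, 0 °C
Reagents that add atoms: acetic anhydride, CC(=O)OC(C)=O
Why: DMAP-catalysed acetylation of the only remaining hydroxyl (C13) occurs at oxygen with retention, and the aldehyde, oxirane and lactone tolerate these mild conditions.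

Step 9
Reactants: 18 (1R,2S)-6-bromo-2-methyl-1-[(2R,3S)-4-methylidene-3-{[(2R,3R)-3-methyl-3-(3-oxopropyl)oxiran-2-yl]methyl}-5-oxooxolan-2-yl]hept-6-en-1-yl acetate
Product: 19 CNP0230083.2 [(1S,3R,4R,7R,12S,13R,14R)-13-acetoxy-3,4-epoxy-7-hydroxycembra-8(19),15(17)-dien-16,14-olide]
Conditions: CrCl2 (6 equiv), NiCl2 (5 mol %), Kishi-type chiral oxazoline–sulfonamide ligand (antipode giving Si-face addition, chosen on a model aldehyde), Et3N, THF/MeCN (0.002 M), rt; aq. work-up
Reagents that add atoms: none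
Why: Nozaki–Hiyama–Kishi macrocyclisation, in which NiCl2-catalysed activation of the 2-bromoalkene, transmetalation to chromium and 1,2-addition to the aldehyde at high dilution close the 14-membered ring and create the exo-methylene carbinol while tolerating acetate, lactone and oxirane, with the sulfonamide ligand on chromium directing Si-face attack to give C7 (R).

**Compound list**
1 | 2,2-dimethoxyacetaldehyde | COC(OC)C=O | starting material
2 | (Z)-crotylboronic acid pinacol ester, 2-[(2Z)-but-2-en-1-yl]-4,4,5,5-tetramethyl-1,3,2-dioxaborolane | C/C=C\CB1OC(C)(C)C(C)(C)O1 | starting material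
3 | (2R,3S)-1,1-dimethoxy-3-methylpent-4-en-2-ol | C=C[C@H](C)[C@@H](O)C(OC)OC | intermediate
4 | 2,3-dibromoprop-1-ene | C=C(Br)CBr | starting material
5 | 9-[(3S,4R)-4-hydroxy-5,5-dimethoxy-3-methylpentyl]-9-borabicyclo[3.3.1]nonane | C1CCC2CCCC1B2CC[C@H](C)[C@@H](O)C(OC)OC | intermediate
6 | (2R,3S)-7-bromo-1,1-dimethoxy-3-methyloct-7-en-2-ol | C=C(Br)CCC[C@H](C)[C@@H](O)C(OC)OC | intermediate
7 | pent-4-yn-1-ol | C#CCCCO | starting material
8 | allyl bromide (3-bromoprop-1-ene) | C=CCBr | starting material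
9 | dimethyl{(1E)-5-[(dimethylalumanyl)oxy]-2-methylpent-1-en-1-yl}alumane | C[Al](C)/C=C(\C)CCCO[Al](C)C | intermediate
10 | (4E)-4-methylocta-4,7-dien-1-ol | C=CC/C=C(\C)CCCO | intermediate
11 | methyl 2-(bromomethyl)prop-2-enoate | C=C(CBr)C(=O)OC | starting material
12 | methyl (2Z,5E)-2-(bromomethyl)-9-hydroxy-6-methylnona-2,5-dienoate | COC(=O)/C(CBr)=C/C/C=C(\C)CCCO | intermediate
13 | (2R,3S)-7-bromo-2-hydroxy-3-methyloct-7-enal | C=C(Br)CCC[C@H](C)[C@@H](O)C=O | intermediate
14 | methyl (3S,4R,5R,6S)-10-bromo-4,5-dihydroxy-3-[(2E)-6-hydroxy-3-methylhex-2-en-1-yl]-6-methyl-2-methylideneundec-10-enoate | C=C(Br)CCC[C@H](C)[C@@H](O)[C@H](O)[C@H](C(=C)C(=O)OC)C/C=C(\C)CCCO | intermediate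
15 | (4S,5R)-5-[(1R,2S)-6-bromo-1-hydroxy-2-methylhept-6-en-1-yl]-4-[(2E)-6-hydroxy-3-methylhex-2-en-1-yl]-3-methylideneoxolan-2-one | C=C(Br)CCC[C@H](C)[C@@H](O)[C@@H]1OC(=O)C(=C)[C@@H]1C/C=C(\C)CCCO | intermediate
16 | (4S,5R)-5-[(1R,2S)-6-bromo-1-hydroxy-2-methylhept-6-en-1-yl]-4-{[(2R,3R)-3-(3-hydroxypropyl)-3-methyloxiran-2-yl]methyl}-3-methylideneoxolan-2-one | C=C(Br)CCC[C@H](C)[C@@H](O)[C@@H]1OC(=O)C(=C)[C@@H]1C[C@H]2O[C@]2(C)CCCO | intermediate
17 | (4S,5R)-5-[(1R,2S)-6-bromo-1-hydroxy-2-methylhept-6-en-1-yl]-4-{[(2R,3R)-3-methyl-3-(3-oxopropyl)oxiran-2-yl]methyl}-3-methylideneoxolan-2-one | C=C(Br)CCC[C@H](C)[C@@H](O)[C@@H]1OC(=O)C(=C)[C@@H]1C[C@H]2O[C@]2(C)CCC=O | intermediate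
18 | (1R,2S)-6-bromo-2-methyl-1-[(2R,3S)-4-methylidene-3-{[(2R,3R)-3-methyl-3-(3-oxopropyl)oxiran-2-yl]methyl}-5-oxooxolan-2-yl]hept-6-en-1-yl acetate | C=C(Br)CCC[C@H](C)[C@@H](OC(C)=O)[C@@H]1OC(=O)C(=C)[C@@H]1C[C@H]2O[C@]2(C)CCC=O | intermediate
19 | CNP0230083.2, (1S,3R,4R,7R,12S,13R,14R)-13-acetoxy-3,4-epoxy-7-hydroxycembra-8(19),15(17)-dien-16,14-olide | C=C1CCC[C@H](C)[C@@H](OC(C)=O)[C@@H]2OC(=O)C(=C)[C@@H]2C[C@H]2O[C@]2(C)CC[C@H]1O | target

**Total step count:** 9. **Longest linear sequence:** 7 (steps 1, 2, 5, 6, 7, 8, 9; the western branch 3, 4, 5–9 is equally long).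

**Three steps most likely to fail**

Step 1 (the proposed new crotylboration): the small, oxygen-rich aldehyde may react through an uncatalysed background path or bind the acid through its acetal oxygens, lowering ee. The fallback sets out from 1 and comes back at 3. It replaces catalyst control by known reagent control: Brown crotylboration with B-(Z)-crotyldiisopinocampheylborane, made from cis-but-2-ene, n-BuLi/KOtBu, (+)-B-methoxydiisopinocampheylborane (from (−)-α-pinene, the antipode that adds to the Re face) and BF3·OEt2, at −78 °C in THF, followed by NaOH/H2O2. It makes no compound outside the list (none F0).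

Step 5 (Barbier union): chelation by the free hydroxyl may give an insufficient 13,14-syn ratio, or the bromide may add through the wrong terminus. The fallback sets out from 6 and 12 and comes back at 15, using Keck chelation-controlled allylstannane chemistry. Alcohol 6 is converted with NaH, 4-methoxybenzyl chloride and Bu4NI into the 4-methoxybenzyl ether F1. Mild acetal hydrolysis (LiBF4, wet MeCN) gives the α-alkoxy aldehyde F2. Bromide 12 is converted with Bu3SnSnBu3 and Pd(PPh3)4 into the allylstannane F3. MgBr2·OEt2 in CH2Cl2 at −20 °C chelates the aldehyde and the ether oxygen of F2, F3 adds in the open syn-selective mode, and acidic work-up closes the ring to the protected lactone F4. DDQ in buffered CH2Cl2/H2O removes the ether and returns 15.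

Step 9 (macrocyclisation): ring strain and ligand–substrate mismatch may give a poor yield or the wrong C7 configuration. The fallback sets out from 18 and comes back at 19, correcting C7 after ring closure. Ligand-free CrCl2/NiCl2 closure in DMSO at high dilution gives the carbinol as an epimer mixture that contains the (7S)-epimer F5. Dess–Martin oxidation of the mixture (NaHCO3 buffer) gives the macrocyclic enone F6. Corey–Bakshi–Shibata reduction with (S)-2-methyl-CBS-oxazaborolidine and catecholborane in toluene at −78 °C, with the alkenyl group as the large substituent, returns the (7R)-alcohol 19.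

**Further compounds**
F0 | step 1 | none | none
F1 | step 5 | 1-({[(2R,3S)-7-bromo-1,1-dimethoxy-3-methyloct-7-en-2-yl]oxy}methyl)-4-methoxybenzene | C=C(Br)CCC[C@H](C)[C@@H](OCc1ccc(OC)cc1)C(OC)OC
F2 | step 5 | (2R,3S)-7-bromo-2-[(4-methoxybenzyl)oxy]-3-methyloct-7-enal | C=C(Br)CCC[C@H](C)[C@@H](OCc1ccc(OC)cc1)C=O
F3 | step 5 | methyl (2Z,5E)-9-hydroxy-6-methyl-2-[(tributylstannyl)methyl]nona-2,5-dienoate | COC(=O)/C(C[Sn](CCCC)(CCCC)CCCC)=C/C/C=C(\C)CCCO
F4 | step 5 | (4S,5R)-5-{(1R,2S)-6-bromo-1-[(4-methoxybenzyl)oxy]-2-methylhept-6-en-1-yl}-4-[(2E)-6-hydroxy-3-methylhex-2-en-1-yl]-3-methylideneoxolan-2-one | C=C(Br)CCC[C@H](C)[C@@H](OCc1ccc(OC)cc1)[C@@H]1OC(=O)C(=C)[C@@H]1C/C=C(\C)CCCO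
F5 | step 9 | (1S,3R,4R,7S,12S,13R,14R)-13-acetoxy-3,4-epoxy-7-hydroxycembra-8(19),15(17)-dien-16,14-olide | C=C1CCC[C@H](C)[C@@H](OC(C)=O)[C@@H]2OC(=O)C(=C)[C@@H]2C[C@H]2O[C@]2(C)CC[C@@H]1O
F6 | step 9 | (1S,3R,4R,12S,13R,14R)-13-acetoxy-3,4-epoxy-7-oxocembra-8(19),15(17)-dien-16,14-olide | C=C1CCC[C@H](C)[C@@H](OC(C)=O)[C@@H]2OC(=O)C(=C)[C@@H]2C[C@H]2O[C@]2(C)CCC1=O
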